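(All runs come from a simulation on assumed constants; noise was put on by code.)

**The constants.** We read two constants off the runs and count turnovers with them. Reading peaks as percent of the Sub charged, we take Tsp as lost one for one with Sub. Thursday's last Sub then gives, by the second-order law, k = 0.00188 mM⁻¹ min⁻¹. Our quantity is the turnover count N, which is k times the Tsp charge c times the time.

all flasks: Sub 22 mM

| run | Tsp | remark | time |
|---|---|---|---|
| Sunday's | 25 mM | run made earlier |  |
| Thursday's | 30 mM | run made earlier |  |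
| Monday's | 41 mM | run made earlier |  |
| alder | 22.0 mM |  | 30 min |
| larch | 44.0 mM |  | 30 min |

| run | time / min | Sub / % | Ofp2 / % | Tgt / % | Tsp2 / % |
|---|---|---|---|---|---|
| Sunday's | 1.33 | 93.5 | 0 | 1.3 | 0 |
| Sunday's | 4.00 | 86.3 | 0 | 7.6 | 1.0 |
| Sunday's | 8.00 | 73.0 | 1.3 | 16.4 | 2.6 |
| Sunday's | 10.0 | 66.9 | 2.6 | 20.1 | 4.3 |
| Sunday's | 15.0 | 57.8 | 4.2 | 27.3 | 2.3 |
| Thursday's | 3.00 | 84.6 | 1.0 | 5.5 | 1.5 |
| Thursday's | 6.00 | 74.5 | 0 | 13.0 | 2.4 |
| Thursday's | 10.0 | 63.5 | 3.7 | 24.6 | 3.5 |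
| Thursday's | 12.0 | 57.0 | 3.7 | 25.2 | 4.2 |
| Thursday's | 15.0 | 51.3 | 5.6 | 31.4 | 5.5 |
| Monday's | 1.33 | 91.5 | 0 | 1.2 | 0 |
| Monday's | 2.50 | 83.8 | 0 | 4.9 | 0.2 |
| Monday's | 4.00 | 75.1 | 0.3 | 11.3 | 1.9 |
| Monday's | 8.00 | 60.2 | 3.1 | 24.3 | 4.2 |
| Monday's | 15.0 | 37.9 | 6.4 | 41.2 | 5.5 |

(readings scatter by 1 percentage point)

- in percentages every species weighs as the Sub in it: one Tsp2 counts as two
- steps that have been proposed: Sub + Tsp -> Sub.Tsp; Sub.Tsp -> Tgt; Sub + Sub.Tsp -> Tsp2; Tgt <-> Ofp; Tgt -> Ofp2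
- a reading of Tgt is of its free form alone

* which of these there is most of at the end, counted by the Sub in it, alder (Ofp2 / Tsp2 / Tgt / Sub)
* which of these there is most of at the end, counted by the Sub in it, larch (Ofp2 / Tsp2 / Tgt / Sub)
* how much there is at the end of the one of these that leads, in percent of the Sub charged: alder
* how much there is at the end of the one of these that leads, in percent of the Sub charged: larch

**Main step.** Take Sub + Tsp, through Sub.Tsp, to Tgt by itself. With equal charges the fraction of Sub left is the reciprocal of one plus N. Alder has N = 1.24, so Sub stands at 44.6%. With a gap d between the charges, the fraction is d over (c times exp(N d/c) minus the Sub charge). Larch has N = 2.48, so 16.9% of its Sub stays. On this step by itself, Tgt is then 55.4% in alder and 83.1% in larch.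

**Side paths.** At 15.0 min in Thursday's run, the readings leave 11.7% that is neither Sub, Tgt nor Ofp2. As an estimate, we subtract that from the Tgt of both flasks.

**Onward loss.** Monday's last Ofp2, over half its last Tgt times the time, reads 0.0207 min⁻¹. Taking the mean age of Tgt as half the time, we reckon that 73.3% survives. Our Tgt is 32.0% in alder, less than its Sub, and 52.3% in larch.

**The forecast.** It says Sub at 44% for alder, “Sub leads narrowly”, and Tgt at 47% for larch. Our larch Tgt stands higher than that, but the leaders are the same.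

**The result.** Alder gives Sub at 44.5% and larch gives Tgt at 46.0%, so the forecast held. N had given Sub 44.6% in alder and 16.9% in larch; those flasks hold 44.5% and 17.5%.

    Sub + Tsp → Sub.Tsp (k = 0.0290 M⁻¹ s⁻¹)
    Sub.Tsp → Tgt (k = 0.00580 s⁻¹)
    Sub + Sub.Tsp → Tsp2 (k = 0.0230 M⁻¹ s⁻¹)
    Tgt ⇌ Ofp (K = 0.410, k = 9.10 × 10⁻⁵ s⁻¹)
    Tgt → Ofp2 (k = 3.70 × 10⁻⁴ s⁻¹)

In larch at 30.0 min, the half-life of Sub by its step with Tsp is 15 min, about half the 31 min of Tgt going to Ofp2. Larch's Tgt goes from 41.1% at 15.0 min to 46.0% at 30.0 min.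

**Second flask.** Read larch at 2.0 h instead: N = 9.93, and the law leaves 0.350% of Sub. That flask holds Sub 0.420% and Tgt 10.9%, and Ofp2 leads at 74.0%.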